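**Retrosynthetic overview**
- Last ring: the bridged 3(2H)-furanone, closed by a transannular C3–O bond from the C10 hydroxyl onto the C1≡C2–C3=O unit of a 10-membered γ-hydroxy-ynone, followed by O15 desilylation.
- 10-membered carbocycle: CO-inserting ring closure (C2–C3 and C3–C4) of a seco vinyl iodide / terminal alkyne.
- Seco compound: zinc Barbier union (C7–C8) of a C6-defined 3-(bromomethyl)butenolide with (R)-3-hydroxy-3-methylpent-4-ynal, then C8 crotonylation.
- Butenolide from 2-butyne-1,4-diol (C4–C6, C15) and ethyl 2-(bromomethyl)acrylate (C7, C11–C13); aldehyde from 4-(trimethylsilyl)but-3-yn-2-one and an allylboron reagent.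
- Ring order: γ-lactone, then 10-membered carbocycle, then furanone (C–O bridge).

Assumption: the target is taken exactly as drawn, (4Z,6S,7S,8R,10R) in germacrane numbering (C12 lactone carbonyl, C13 exocyclic methylene, C14 methyl on C10, C15 hydroxymethyl on C4); these locants are used throughout.

**Step 1**
Reactants: 1 2-butyne-1,4-diol
Product: 2 4-[(tert-butyldimethylsilyl)oxy]but-2-yn-1-ol
Conditions: TBSCl (1.0 equiv), imidazole (1.1 equiv), 1 (3 equiv), THF, 0 °C → rt
Reagents that add atoms: tert-butyldimethylsilyl chloride, CC(C)(C)[Si](C)(C)Cl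
Why: Silyl ether formation on one hydroxyl of the symmetric diol is made selective by using the cheap diol in excess (statistical monoprotection).

**Step 2**
Reactants: 2 4-[(tert-butyldimethylsilyl)oxy]but-2-yn-1-ol
Product: 4 (Z)-4-[(tert-butyldimethylsilyl)oxy]-3-iodobut-2-en-1-ol, via cyclic sodium alkenylalanate 3 (not isolated)
Conditions: NaAlH2(OCH2CH2OMe)2 (1.5 equiv), THF, 0 °C → rt; then I2, THF, −78 → 0 °C
Reagents that add atoms: iodine, II
Why: Hydroxyl-directed trans-hydroalumination of the propargylic alcohol and iodinolysis of the C–Al bond with retention put iodine on C4 cis to C6, which fixes the later Z-configured C4=C5 bond.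

**Step 3**
Reactants: 4 (Z)-4-[(tert-butyldimethylsilyl)oxy]-3-iodobut-2-en-1-ol
Product: 5 (Z)-4-[(tert-butyldimethylsilyl)oxy]-3-iodobut-2-enal
Conditions: MnO2 (15 equiv), CH2Cl2, rt
Reagents that add atoms: none
Why: Allylic alcohol oxidation on MnO2 is mild and neutral, so the Z geometry, the C–I bond and the silyl ether survive.

**Step 4**
Reactants: 5 (Z)-4-[(tert-butyldimethylsilyl)oxy]-3-iodobut-2-enal; 6 ethyl 2-(bromomethyl)acrylate
Product: 9 (R)-5-[(Z)-3-((tert-butyldimethylsilyl)oxy)-2-iodoprop-1-en-1-yl]-3-methylenedihydrofuran-2(3H)-one, via trimethylsilyl ether 7 (not isolated), via hydroxy ester 8 (not isolated)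
Conditions: CrCl2 (10 mol%), chiral 1,8-bis(oxazolin-2-yl)carbazole ligand (12 mol%), iPr2NEt (30 mol%), Mn powder (2 equiv), Me3SiCl (1.5 equiv), THF, rt; aq. citric acid; then PPTS (10 mol%), toluene, 50 °C
Reagents that add atoms: none
Why: Catalytic asymmetric Nozaki–Hiyama-type 2-(ethoxycarbonyl)allylation in which the ligand-bound allylchromium adds to the Re face of the aldehyde to set C6 (R in 9; the ligand antipode is chosen accordingly), the vinyl iodide being inert to divalent chromium without nickel, and mild acid then closes the γ-lactone.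

**Step 5**
Reactants: 9 (R)-5-[(Z)-3-((tert-butyldimethylsilyl)oxy)-2-iodoprop-1-en-1-yl]-3-methylenedihydrofuran-2(3H)-one
Product: 11 (R)-3-(bromomethyl)-5-[(Z)-3-((tert-butyldimethylsilyl)oxy)-2-iodoprop-1-en-1-yl]furan-2(5H)-one, via dibromide 10 (not isolated)
Conditions: Br2 (1.05 equiv), CH2Cl2, −78 → −20 °C, dark; then iPr2NEt (1.2 equiv), −20 → 0 °C
Reagents that add atoms: bromine, BrBr
Why: Bromine adds to the exocyclic 1,1-disubstituted alkene (the iodoalkene is deactivated by iodine and two allylic C–O bonds) and the hindered base removes HBr by E2 across C7–C11 (bromination–dehydrobromination), giving the conjugated butenolide without touching C6.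

**Step 6**
Reactants: 12 4-(trimethylsilyl)but-3-yn-2-one
Product: 14 (R)-3-methylhex-5-en-1-yn-3-ol, via tertiary borate 13 (not isolated)
Conditions: allylB(OiPr)2 (1.5 equiv), (S)-3,3′-Br2-BINOL (15 mol%), PhCF3–toluene, −35 °C; then K2CO3, MeOH, rt
Reagents that add atoms: allyldiisopropoxyborane, C=CCB(OC(C)C)OC(C)C
Why: BINOL-catalysed asymmetric allylboration of a ketone through a closed six-membered transition state, the silylalkynyl group taking the place of the aryl group of aryl methyl ketones so that the (S)-catalyst should give the (R)-carbinol (C10; the antipode is used if the sense proves opposite), after which K2CO3/MeOH cleaves the borate and the C–Si bond.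

**Step 7**
Reactants: 14 (R)-3-methylhex-5-en-1-yn-3-ol
Product: 16 (R)-3-hydroxy-3-methylpent-4-ynal, via ozonide 15 (not isolated)
Conditions: O3, CH2Cl2, −78 °C (stopped at first blue tinge); then Me2S, −78 °C → rt; solution used without purification
Reagents that add atoms: ozone, O=[O+][O-]
Why: Ozonolysis with reductive work-up, ozone attacking the terminal alkene much faster than the terminal alkyne and leaving C10 untouched.

**Step 8**
Reactants: 11 (R)-3-(bromomethyl)-5-[(Z)-3-((tert-butyldimethylsilyl)oxy)-2-iodoprop-1-en-1-yl]furan-2(5H)-one; 16 (R)-3-hydroxy-3-methylpent-4-ynal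
Product: 17 (4S,5R)-5-[(Z)-3-((tert-butyldimethylsilyl)oxy)-2-iodoprop-1-en-1-yl]-4-[(1R,3R)-1,3-dihydroxy-3-methylpent-4-yn-1-yl]-3-methylenedihydrofuran-2(3H)-one
Conditions: Zn dust (3 equiv), THF–sat. aq. NH4Cl (2:1), 0 °C → rt
Reagents that add atoms: none
Why: Zinc Barbier allylation (SE2′) through a closed chair transition state, the allylzinc reacting at C7 anti to the C6 side chain (trans-lactone, sets C7) and the ring-locked E-type γ-substituent giving the 7,8-syn carbinol (sets C8 as R), while the exocyclic methylene is regenerated.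

**Step 9**
Reactants: 17 (4S,5R)-5-[(Z)-3-((tert-butyldimethylsilyl)oxy)-2-iodoprop-1-en-1-yl]-4-[(1R,3R)-1,3-dihydroxy-3-methylpent-4-yn-1-yl]-3-methylenedihydrofuran-2(3H)-one
Product: 18 (1R,3R)-1-[(2R,3S)-2-[(Z)-3-((tert-butyldimethylsilyl)oxy)-2-iodoprop-1-en-1-yl]-4-methylene-5-oxotetrahydrofuran-3-yl]-3-hydroxy-3-methylpent-4-yn-1-yl (E)-but-2-enoate
Conditions: (E)-crotonic anhydride (1.5 equiv), Et3N, DMAP (10 mol%), CH2Cl2, 0 °C
Reagents that add atoms: (E)-but-2-enoic anhydride, C/C=C/C(=O)OC(=O)/C=C/C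
Why: DMAP-catalysed acylation is selective for the secondary C8 hydroxyl over the tertiary propargylic C10 hydroxyl and installs the (E)-crotonate without stereochemical change.

**Step 10**
Reactants: 18 (1R,3R)-1-[(2R,3S)-2-[(Z)-3-((tert-butyldimethylsilyl)oxy)-2-iodoprop-1-en-1-yl]-4-methylene-5-oxotetrahydrofuran-3-yl]-3-hydroxy-3-methylpent-4-yn-1-yl (E)-but-2-enoate
Product: 19 (4Z,6S,7S,8R,10R)-8-[(E)-but-2-enoyloxy]-15-[(tert-butyldimethylsilyl)oxy]-10-hydroxy-3-oxogermacra-4,11(13)-dien-1-yn-6,12-olide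
Conditions: PdCl2(PPh3)2 (10 mol%), CuI (10 mol%), Et3N (3 equiv), CO (1 atm), THF, 40 °C, syringe-pump addition of 18 (final 1 mM)
Reagents that add atoms: carbon monoxide, [C-]#[O+]
Why: Carbonylative Sonogashira coupling run as a macrocyclisation, in which zerovalent palladium inserts into the C4–I bond with retention of the Z geometry, CO insertion gives an acylpalladium that couples with the copper acetylide at high dilution, and the direct coupling is disfavoured because it would give a more strained 9-membered enyne.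

**Step 11**
Reactants: 19 (4Z,6S,7S,8R,10R)-8-[(E)-but-2-enoyloxy]-15-[(tert-butyldimethylsilyl)oxy]-10-hydroxy-3-oxogermacra-4,11(13)-dien-1-yn-6,12-olide
Product: 21 (4Z,6S,7S,8R,10R)-8-[(E)-but-2-enoyloxy]-15-hydroxy-1-oxo-3,10-epoxygermacra-2,4,11(13)-trien-6,12-olide (CNP0225232.1), via silyl ether 20 (not isolated)
Conditions: (4-CF3C6H4)3PAuCl/AgOTf (5 mol% each), H2O (1 equiv), 1,4-dioxane, 40 °C; then HF·pyridine, THF–pyridine, 0 °C → rt
Reagents that add atoms: water, O
Why: Proposed new method: transannular gold-catalysed hydrative cycloisomerisation of a strained macrocyclic γ-hydroxy-ynone, in which monovalent gold π-activates the bent C1≡C2 bond, water adds at C1 (β to the C3 ketone, with strain release), the C10 hydroxyl captures C3 of the resulting β-diketone and dehydration returns the water, forging the C3–O bridge with C10 untouched, the closest known reaction being the gold-catalysed cyclisation of open-chain γ-hydroxyalkynones to 3(2H)-furanones, not yet shown transannularly in a medium ring; fluoride then frees O15.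

**Compound list**
1 | 2-butyne-1,4-diol | OCC#CCO | starting material
2 | 4-[(tert-butyldimethylsilyl)oxy]but-2-yn-1-ol | OCC#CCO[Si](C)(C)C(C)(C)C | intermediate
3 | sodium 3-{[(tert-butyldimethylsilyl)oxy]methyl}-2,2-bis(2-methoxyethoxy)-2,5-dihydro-1,2-oxaaluminol-2-uide (cyclic alkenylalanate) | [Na+].COCCO[Al-]1(OCCOC)OCC=C1CO[Si](C)(C)C(C)(C)C | intermediate
4 | (Z)-4-[(tert-butyldimethylsilyl)oxy]-3-iodobut-2-en-1-ol | OC/C=C(/CO[Si](C)(C)C(C)(C)C)I | intermediate
5 | (Z)-4-[(tert-butyldimethylsilyl)oxy]-3-iodobut-2-enal | O=C/C=C(/CO[Si](C)(C)C(C)(C)C)I | intermediate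
6 | ethyl 2-(bromomethyl)acrylate | C=C(CBr)C(=O)OCC | starting material
7 | ethyl (4R,5Z)-7-[(tert-butyldimethylsilyl)oxy]-6-iodo-2-methylidene-4-[(trimethylsilyl)oxy]hept-5-enoate | CCOC(=O)C(=C)C[C@@H](O[Si](C)(C)C)/C=C(/CO[Si](C)(C)C(C)(C)C)I | intermediate
8 | ethyl (4R,5Z)-7-[(tert-butyldimethylsilyl)oxy]-4-hydroxy-6-iodo-2-methylidenehept-5-enoate | CCOC(=O)C(=C)C[C@@H](O)/C=C(/CO[Si](C)(C)C(C)(C)C)I | intermediate
9 | (R)-5-[(Z)-3-((tert-butyldimethylsilyl)oxy)-2-iodoprop-1-en-1-yl]-3-methylenedihydrofuran-2(3H)-one | C=C1C(=O)O[C@@H](/C=C(/CO[Si](C)(C)C(C)(C)C)I)C1 | intermediate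
10 | (5R)-3-bromo-3-(bromomethyl)-5-[(Z)-3-((tert-butyldimethylsilyl)oxy)-2-iodoprop-1-en-1-yl]dihydrofuran-2(3H)-one (C3 epimers) | BrCC1(Br)C(=O)O[C@@H](/C=C(/CO[Si](C)(C)C(C)(C)C)I)C1 | intermediate
11 | (R)-3-(bromomethyl)-5-[(Z)-3-((tert-butyldimethylsilyl)oxy)-2-iodoprop-1-en-1-yl]furan-2(5H)-one | BrCC1=C[C@H](/C=C(/CO[Si](C)(C)C(C)(C)C)I)OC1=O | intermediate
12 | 4-(trimethylsilyl)but-3-yn-2-one | CC(=O)C#C[Si](C)(C)C | starting material
13 | diisopropyl (R)-3-methyl-1-(trimethylsilyl)hex-5-en-1-yn-3-yl borate | C=CC[C@@](C)(OB(OC(C)C)OC(C)C)C#C[Si](C)(C)C | intermediate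
14 | (R)-3-methylhex-5-en-1-yn-3-ol | C=CC[C@@](C)(O)C#C | intermediate
15 | (2R)-2-methyl-1-(1,2,4-trioxolan-3-yl)but-3-yn-2-ol (ozonide, epimers at the trioxolane carbon) | C#C[C@](C)(O)CC1OCOO1 | intermediate
16 | (R)-3-hydroxy-3-methylpent-4-ynal | O=CC[C@@](C)(O)C#C | intermediate
17 | (4S,5R)-5-[(Z)-3-((tert-butyldimethylsilyl)oxy)-2-iodoprop-1-en-1-yl]-4-[(1R,3R)-1,3-dihydroxy-3-methylpent-4-yn-1-yl]-3-methylenedihydrofuran-2(3H)-one | C=C1C(=O)O[C@@H](/C=C(/CO[Si](C)(C)C(C)(C)C)I)[C@@H]1[C@H](O)C[C@@](C)(O)C#C | intermediate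
18 | (1R,3R)-1-[(2R,3S)-2-[(Z)-3-((tert-butyldimethylsilyl)oxy)-2-iodoprop-1-en-1-yl]-4-methylene-5-oxotetrahydrofuran-3-yl]-3-hydroxy-3-methylpent-4-yn-1-yl (E)-but-2-enoate | C=C1C(=O)O[C@@H](/C=C(/CO[Si](C)(C)C(C)(C)C)I)[C@@H]1[C@H](OC(=O)/C=C/C)C[C@@](C)(O)C#C | intermediate
19 | (4Z,6S,7S,8R,10R)-8-[(E)-but-2-enoyloxy]-15-[(tert-butyldimethylsilyl)oxy]-10-hydroxy-3-oxogermacra-4,11(13)-dien-1-yn-6,12-olide | C=C1C(=O)O[C@H]2/C=C(/CO[Si](C)(C)C(C)(C)C)C(=O)C#C[C@](C)(O)C[C@@H](OC(=O)/C=C/C)[C@H]12 | intermediate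
20 | (4Z,6S,7S,8R,10R)-8-[(E)-but-2-enoyloxy]-15-[(tert-butyldimethylsilyl)oxy]-1-oxo-3,10-epoxygermacra-2,4,11(13)-trien-6,12-olide | C=C1C(=O)O[C@H]2/C=C(/CO[Si](C)(C)C(C)(C)C)C3=CC(=O)[C@@](C)(C[C@@H](OC(=O)/C=C/C)[C@H]12)O3 | intermediate
21 | (4Z,6S,7S,8R,10R)-8-[(E)-but-2-enoyloxy]-15-hydroxy-1-oxo-3,10-epoxygermacra-2,4,11(13)-trien-6,12-olide (CNP0225232.1) | C=C1C(=O)O[C@H]2/C=C(/CO)C3=CC(=O)[C@@](C)(C[C@@H](OC(=O)/C=C/C)[C@H]12)O3 | target

**Totals**
Total step count: 11 (each one-pot sequence counted once). Longest linear sequence: 9 (steps 1–5, then 8–11).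

**Three steps most likely to fail**

Step 11 (the proposed new step). The risks are that the strained ynone follows another gold pathway (for example a Meyer–Schuster-type shift) or that water adds with the wrong regiochemistry. The fallback uses two classical polar steps, sets out from 19 and comes back at 20. Phosphine-catalysed conjugate addition of methanol to the ynone (PMe3 10 mol%, MeOH 5 equiv, CH2Cl2, 0 °C) gives the β-methoxy enone (4Z,6S,7S,8R,10R)-8-[(E)-but-2-enoyloxy]-15-[(tert-butyldimethylsilyl)oxy]-10-hydroxy-1-methoxy-3-oxogermacra-1,4,11(13)-trien-6,12-olide F4. PPTS in wet acetone then effects hemiketalisation of the C10 hydroxyl onto C3 and loss of methanol (the long-known acid cyclisation of hydroxy β-alkoxy enones to 3(2H)-furanones) to give 20, which is desilylated with HF·pyridine as in the route.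

Step 10. The risks are oligomerisation, ring strain, and capture of the acylpalladium by the exocyclic methylene. The fallback sets out from 18 and comes back at 19. The terminal alkyne is stannylated under neutral conditions (Bu3SnOMe, neat, 60 °C, methanol removed in vacuo) to the alkynylstannane (1R,3R)-1-[(2R,3S)-2-[(Z)-3-((tert-butyldimethylsilyl)oxy)-2-iodoprop-1-en-1-yl]-4-methylene-5-oxotetrahydrofuran-3-yl]-3-hydroxy-3-methyl-5-(tributylstannyl)pent-4-yn-1-yl (E)-but-2-enoate F3. The ring is then closed by a carbonylative Stille coupling (Pd2(dba)3, AsPh3, CO 1 atm, THF, 50 °C, high dilution), an amine- and copper-free manifold with precedent for macrocyclic ring closure under CO.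

Step 5. The risks are competing bromination of the iodoalkene and base-induced epimerisation at C6. The fallback builds the butenolide by metathesis instead, sets out from 5 and comes back at 11. Enal 5 is vinylated enantioselectively (Zn(CH=CH2)2, (+)-MIB-type amino-alcohol catalyst, toluene, 0 °C) to (R,Z)-6-[(tert-butyldimethylsilyl)oxy]-5-iodohexa-1,4-dien-3-ol F1. Esterification with 2-(bromomethyl)acryloyl chloride (2,6-lutidine, CH2Cl2, −20 °C) gives (R,Z)-6-[(tert-butyldimethylsilyl)oxy]-5-iodohexa-1,4-dien-3-yl 2-(bromomethyl)acrylate F2. Ring-closing metathesis (second-generation Hoveyda–Grubbs catalyst, toluene, 80 °C) forms the C7=C11 bond and delivers 11 without electrophilic bromine or amine base.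

**Further compounds**
F1 | step 5 | (R,Z)-6-[(tert-butyldimethylsilyl)oxy]-5-iodohexa-1,4-dien-3-ol | C=C[C@@H](O)/C=C(/CO[Si](C)(C)C(C)(C)C)I
F2 | step 5 | (R,Z)-6-[(tert-butyldimethylsilyl)oxy]-5-iodohexa-1,4-dien-3-yl 2-(bromomethyl)acrylate | C=C[C@@H](OC(=O)C(=C)CBr)/C=C(/CO[Si](C)(C)C(C)(C)C)I
F3 | step 10 | (1R,3R)-1-[(2R,3S)-2-[(Z)-3-((tert-butyldimethylsilyl)oxy)-2-iodoprop-1-en-1-yl]-4-methylene-5-oxotetrahydrofuran-3-yl]-3-hydroxy-3-methyl-5-(tributylstannyl)pent-4-yn-1-yl (E)-but-2-enoate | C=C1C(=O)O[C@@H](/C=C(/CO[Si](C)(C)C(C)(C)C)I)[C@@H]1[C@H](OC(=O)/C=C/C)C[C@@](C)(O)C#C[Sn](CCCC)(CCCC)CCCC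
F4 | step 11 | (4Z,6S,7S,8R,10R)-8-[(E)-but-2-enoyloxy]-15-[(tert-butyldimethylsilyl)oxy]-10-hydroxy-1-methoxy-3-oxogermacra-1,4,11(13)-trien-6,12-olide | C=C1C(=O)O[C@H]2/C=C(/CO[Si](C)(C)C(C)(C)C)C(=O)/C=C(/OC)[C@](C)(O)C[C@@H](OC(=O)/C=C/C)[C@H]12
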